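The target hides a repeat. Once O1–C2 is set aside, both aromatic rings are the same 4-prenylresorcinol. Ring A is bound to the carbonyl carbon C4 through C4a and ring B to C3 through C1′, and these two positions match (oxygen ortho and para, prenyl meta). Cutting C4–C4a and C3–C1′ leaves two copies of one aryl nucleophile and a three-carbon bis-electrophile. A single palladium-catalysed twofold Negishi coupling of [5-prenyl-2,4-bis(TIPS-oxy)phenyl]zinc chloride with 2-bromoacryloyl chloride forms both bonds. It delivers the whole carbon skeleton as an acyclic 1,2-diarylpropenone. Fluoride then closes O1–C2, and C3 is fixed by transfer-hydrogenative dynamic kinetic resolution and re-oxidation.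

Key step: step 5

Assumption: the SMILES descriptor corresponds to (3S); because C3–H is benzylic and α to the ketone it is treated as base-labile, so C3 is fixed late and only non-basic or buffered media follow (prenyl = 3-methylbut-2-enyl, TIPS = triisopropylsilyl).

Step 1
Reactants: 1 4,6-dibromoresorcinol
Product: 2 1,5-dibromo-2,4-bis(triisopropylsilyloxy)benzene
Conditions: TIPSCl (2.4 equiv), imidazole (5 equiv), DMF, 25 → 40 °C
Reagents that add atoms: triisopropylsilyl chloride, CC(C)[Si](Cl)(C(C)C)C(C)C
Why: Imidazole-promoted O-silylation of both phenols; TIPS is preferred to smaller silyl groups because it resists the O-to-C 1,3-silyl shift (retro-Brook rearrangement) that threatens an aryl anion next to a silyloxy group in steps 2 and 3, and it later leaves with fluoride rather than with the acid that would cyclise o-prenylphenols to chromans.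

Step 2
Reactants: 2 1,5-dibromo-2,4-bis(triisopropylsilyloxy)benzene; 3 prenyl bromide (1-bromo-3-methylbut-2-ene)
Product: 6 1-bromo-5-prenyl-2,4-bis(triisopropylsilyloxy)benzene, via bromoaryllithium 4 (not isolated), via bromoarylcopper 5 (not isolated)
Conditions: n-BuLi (1.0 equiv), THF, −78 °C, 15 min; CuBr·SMe2 (1.0 equiv, in Me2S–THF), −78 °C; 3 (1.3 equiv), −78 → 0 °C
Reagents that add atoms: none
Why: Bromine–lithium exchange on the C2v-symmetric dibromide gives the same aryllithium whichever bromine reacts and stops after one exchange because the anion deactivates the ring, and the derived arylcopper undergoes copper-mediated allylic substitution at the unhindered primary carbon of prenyl bromide (SN2 rather than SN2′), the mixture being kept cold until lithium has been replaced by copper.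

Step 3
Reactants: 6 1-bromo-5-prenyl-2,4-bis(triisopropylsilyloxy)benzene
Product: 8 [5-prenyl-2,4-bis(triisopropylsilyloxy)phenyl]zinc chloride, via aryllithium 7 (not isolated)
Conditions: n-BuLi (1.0 equiv), THF, −78 °C, 15 min; ZnCl2 (1.1 equiv, 1.0 M in THF), −78 °C → rt; titrated with I2 and kept as a THF solution
Reagents that add atoms: zinc chloride, Cl[Zn]Cl
Why: Bromine–lithium exchange followed at −78 °C by lithium-to-zinc transmetallation is the standard entry to Negishi reagents, and the covalent C–Zn bond neither attacks the neighbouring silicon nor deprotonates the benzylic-allylic CH2 of the prenyl group, so the solution can be warmed and stored.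

Step 4
Reactants: 9 2-bromoacrylic acid
Product: 10 2-bromoacryloyl chloride
Conditions: (COCl)2 (1.05 equiv), DMF (cat.), BHT (trace), CH2Cl2, 0 °C → rt; volatiles removed cold; used at once
Reagents that add atoms: oxalyl chloride, O=C(Cl)C(=O)Cl
Why: DMF-catalysed (Vilsmeier-type) conversion of a carboxylic acid into its chloride gives only gaseous by-products, the low temperature and the inhibitor protect the polymerisable α-bromoacryloyl unit, and removing residual oxalyl chloride keeps it from consuming 8.

Step 5
Reactants: 8 [5-prenyl-2,4-bis(triisopropylsilyloxy)phenyl]zinc chloride (2.2 equiv); 10 2-bromoacryloyl chloride (1.0 equiv)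
Product: 12 1,2-bis[5-prenyl-2,4-bis(triisopropylsilyloxy)phenyl]prop-2-en-1-one, via bromovinyl ketone 11 (not isolated)
Conditions: Pd(dba)2 (5 mol %), P(2-furyl)3 (10 mol %), THF; 10 added over 1 h at 0 °C, then 25 → 40 °C
Reagents that add atoms: none
Why: Pd(0) inserts into the acyl C–Cl bond of 10; transmetallation from 8 and reductive elimination give bromovinyl ketone 11, whose carbonyl-activated C–Br bond then passes through a second oxidative addition/transmetallation/reductive elimination cycle with another equivalent of 8, forming C4–C4a and C3–C1′ in that order. The closest known reaction types are the Negishi acylation of acid chlorides (enoyl chlorides included) and the Negishi coupling of α-halo enones, run here back to back with one catalyst. No ring is closed and no stereocentre is created. Site selectivity between the two carbon–halogen bonds is not required, because the same aryl group ends up on both carbons and either order of events converges on 12. What is required is cross-coupling in preference to 1,4-addition to 11 or 12 and to polymerisation of 10: an arylzinc chloride is a poor conjugate donor without copper or nickel, its ortho TIPS-oxy group shields the C–Zn bond further, and slow addition of 10 into excess 8 keeps the free electrophile scarce. Tri(2-furyl)phosphine is chosen as a weak donor that speeds transmetallation and reductive elimination at the crowded vinylpalladium stage, and the start at 0 °C keeps the acylpalladium from losing CO.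

Step 6
Reactants: 12 1,2-bis[5-prenyl-2,4-bis(triisopropylsilyloxy)phenyl]prop-2-en-1-one
Product: 14 rac-3-(2,4-dihydroxy-5-prenylphenyl)-7-hydroxy-6-prenylchroman-4-one, via tetraphenol enone 13 (not isolated)
Conditions: TBAF (4.4 equiv), degassed THF (0.02 M), 0 °C → rt, Ar; AcOH quench
Reagents that add atoms: none
Why: Fluoride cleavage of all four aryl silyl ethers (so ring-A and ring-B ethers need not be told apart) is followed by intramolecular oxa-Michael addition, in which the ring-A ortho phenoxide attacks C2 in the 6-endo-trig closure that also ends the classical deoxybenzoin–formaldehyde isoflavanone synthesis, whereas the 2′-oxygen would need a strained 5-endo-trig path, intermolecular additions are reversible, and C3 is knowingly formed racemic.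

Step 7
Reactants: 14 rac-3-(2,4-dihydroxy-5-prenylphenyl)-7-hydroxy-6-prenylchroman-4-one
Product: 15 rac-6-prenyl-3-[5-prenyl-2,4-bis(triisopropylsilyloxy)phenyl]-7-(triisopropylsilyloxy)chroman-4-one
Conditions: TIPSCl (3.6 equiv), imidazole (7 equiv), DMAP (cat.), DMF, 40 °C
Reagents that add atoms: triisopropylsilyl chloride, CC(C)[Si](Cl)(C(C)C)C(C)C
Why: Imidazole-promoted silylation caps the three phenols, which would otherwise be oxidised in step 9 and would let the C4 alcohol of step 8 ionise to a quinone methide, and TIPS withstands the formic acid–triethylamine medium even at the ketone-conjugated O7.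

Step 8
Reactants: 15 rac-6-prenyl-3-[5-prenyl-2,4-bis(triisopropylsilyloxy)phenyl]-7-(triisopropylsilyloxy)chroman-4-one
Product: 16 (3S,4S)-6-prenyl-3-[5-prenyl-2,4-bis(triisopropylsilyloxy)phenyl]-7-(triisopropylsilyloxy)chroman-4-ol (3,4-cis)
Conditions: RuCl[(S,S)-TsDPEN](p-cymene) (2 mol %), HCO2H–Et3N (5:2), EtOAc, 40 °C
Reagents that add atoms: none
Why: Noyori–Ikariya asymmetric transfer hydrogenation under dynamic kinetic resolution is a reaction type established for isoflavanones: triethylamine interconverts the C3 enantiomers through the enol, the (S,S)-catalyst delivers hydride to the C4 face that gives (4S) with ring A in the aryl role of the aryl-ketone model, and only the (3S)-ketone offers that face anti to its 3-aryl group, so the cis-(3S,4S) alcohol should result while the prenyl C=C bonds are ignored by the outer-sphere hydride transfer.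

Step 9
Reactants: 16 (3S,4S)-6-prenyl-3-[5-prenyl-2,4-bis(triisopropylsilyloxy)phenyl]-7-(triisopropylsilyloxy)chroman-4-ol
Product: 17 (3S)-6-prenyl-3-[5-prenyl-2,4-bis(triisopropylsilyloxy)phenyl]-7-(triisopropylsilyloxy)chroman-4-one
Conditions: Dess–Martin periodinane (1.2 equiv), CH2Cl2, 0 °C → rt
Reagents that add atoms: none
Why: Dess–Martin oxidation of the secondary benzylic alcohol erases the auxiliary C4 stereocentre in a base-free, weakly acidic medium that should not enolise the new ketone, so C3 stays (S), and aryl silyl ethers and trisubstituted alkenes are inert to the periodinane.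

Step 10
Reactants: 17 (3S)-6-prenyl-3-[5-prenyl-2,4-bis(triisopropylsilyloxy)phenyl]-7-(triisopropylsilyloxy)chroman-4-one
Product: 18 (3S)-3-(2,4-dihydroxy-5-prenylphenyl)-7-hydroxy-6-prenylchroman-4-one
Conditions: TBAF (3.3 equiv), AcOH (5 equiv), THF, 0 °C; pH 5–6 work-up
Reagents that add atoms: none
Why: Fluoride cleavage of aryl silyl ethers in an acetic-acid-buffered medium protonates each phenoxide as it forms, so the mixture should never become basic enough to enolise C3–H, and the absence of strong acid spares the o-prenylphenol units from chroman formation.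

Compound list
1 | 4,6-dibromoresorcinol | Oc1cc(O)c(Br)cc1Br | starting material
2 | 1,5-dibromo-2,4-bis(triisopropylsilyloxy)benzene | Brc1cc(Br)c(O[Si](C(C)C)(C(C)C)C(C)C)cc1O[Si](C(C)C)(C(C)C)C(C)C | intermediate
3 | prenyl bromide | CC(C)=CCBr | starting material
4 | 5-bromo-2,4-bis(triisopropylsilyloxy)phenyllithium (not isolated) | [Li]c1cc(Br)c(O[Si](C(C)C)(C(C)C)C(C)C)cc1O[Si](C(C)C)(C(C)C)C(C)C | intermediate
5 | 5-bromo-2,4-bis(triisopropylsilyloxy)phenylcopper (not isolated) | [Cu]c1cc(Br)c(O[Si](C(C)C)(C(C)C)C(C)C)cc1O[Si](C(C)C)(C(C)C)C(C)C | intermediate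
6 | 1-bromo-5-prenyl-2,4-bis(triisopropylsilyloxy)benzene | CC(C)=CCc1cc(Br)c(O[Si](C(C)C)(C(C)C)C(C)C)cc1O[Si](C(C)C)(C(C)C)C(C)C | intermediate
7 | 5-prenyl-2,4-bis(triisopropylsilyloxy)phenyllithium (not isolated) | CC(C)=CCc1cc([Li])c(O[Si](C(C)C)(C(C)C)C(C)C)cc1O[Si](C(C)C)(C(C)C)C(C)C | intermediate
8 | [5-prenyl-2,4-bis(triisopropylsilyloxy)phenyl]zinc chloride (THF solution) | CC(C)=CCc1cc([Zn]Cl)c(O[Si](C(C)C)(C(C)C)C(C)C)cc1O[Si](C(C)C)(C(C)C)C(C)C | intermediate
9 | 2-bromoacrylic acid | C=C(Br)C(=O)O | starting material
10 | 2-bromoacryloyl chloride | C=C(Br)C(=O)Cl | intermediate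
11 | 2-bromo-1-[5-prenyl-2,4-bis(triisopropylsilyloxy)phenyl]prop-2-en-1-one (not isolated) | C=C(Br)C(=O)c1cc(CC=C(C)C)c(O[Si](C(C)C)(C(C)C)C(C)C)cc1O[Si](C(C)C)(C(C)C)C(C)C | intermediate
12 | 1,2-bis[5-prenyl-2,4-bis(triisopropylsilyloxy)phenyl]prop-2-en-1-one | C=C(C(=O)c1cc(CC=C(C)C)c(O[Si](C(C)C)(C(C)C)C(C)C)cc1O[Si](C(C)C)(C(C)C)C(C)C)c1cc(CC=C(C)C)c(O[Si](C(C)C)(C(C)C)C(C)C)cc1O[Si](C(C)C)(C(C)C)C(C)C | intermediate
13 | 1,2-bis(2,4-dihydroxy-5-prenylphenyl)prop-2-en-1-one (not isolated) | C=C(C(=O)c1cc(CC=C(C)C)c(O)cc1O)c1cc(CC=C(C)C)c(O)cc1O | intermediate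
14 | rac-3-(2,4-dihydroxy-5-prenylphenyl)-7-hydroxy-6-prenylchroman-4-one | CC(C)=CCc1cc2c(cc1O)OCC(c1cc(CC=C(C)C)c(O)cc1O)C2=O | intermediate
15 | rac-6-prenyl-3-[5-prenyl-2,4-bis(triisopropylsilyloxy)phenyl]-7-(triisopropylsilyloxy)chroman-4-one | CC(C)=CCc1cc2c(cc1O[Si](C(C)C)(C(C)C)C(C)C)OCC(c1cc(CC=C(C)C)c(O[Si](C(C)C)(C(C)C)C(C)C)cc1O[Si](C(C)C)(C(C)C)C(C)C)C2=O | intermediate
16 | (3S,4S)-6-prenyl-3-[5-prenyl-2,4-bis(triisopropylsilyloxy)phenyl]-7-(triisopropylsilyloxy)chroman-4-ol, aryl and OH cis | CC(C)=CCc1cc2c(cc1O[Si](C(C)C)(C(C)C)C(C)C)OC[C@H](c1cc(CC=C(C)C)c(O[Si](C(C)C)(C(C)C)C(C)C)cc1O[Si](C(C)C)(C(C)C)C(C)C)[C@@H]2O | intermediate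
17 | (3S)-6-prenyl-3-[5-prenyl-2,4-bis(triisopropylsilyloxy)phenyl]-7-(triisopropylsilyloxy)chroman-4-one | CC(C)=CCc1cc2c(cc1O[Si](C(C)C)(C(C)C)C(C)C)OC[C@H](c1cc(CC=C(C)C)c(O[Si](C(C)C)(C(C)C)C(C)C)cc1O[Si](C(C)C)(C(C)C)C(C)C)C2=O | intermediate
18 | (3S)-3-(2,4-dihydroxy-5-prenylphenyl)-7-hydroxy-6-prenylchroman-4-one | CC(C)=CCc1cc2c(cc1O)OC[C@H](c1cc(CC=C(C)C)c(O)cc1O)C2=O | target

Total step count: 10. Longest linear sequence: 9 (steps 1–3 and 5–10, from 1); step 4 is a one-step side branch.

Steps most likely to fail

Step 5. The electrophile may polymerise or be consumed by zinc-salt-promoted opening of THF. The acylpalladium may lose CO. The second catalytic cycle may stall at the crowded transmetallation, so that the mono-coupled stage lingers and is lost to conjugate addition. The fallback separates the two bond formations and replaces the palladium acylation by a carbonyl addition. It sets out from 8 and 7 (both made from 6) and comes back to the route at 12. Negishi coupling of 8 with commercial 2-bromoacrolein (C=C(Br)C=O) under the same Pd/tri(2-furyl)phosphine catalyst should give the 2-arylpropenal F1. Aryllithium 7 is then added at −78 °C, where 1,2-addition to an enal is fast, to give the racemic diaryl allylic alcohol F2. Oxidation of this doubly activated alcohol with MnO2 in CH2Cl2 gives 12.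

Step 8. Hydride transfer to the hindered, electron-rich ketone may be sluggish. Epimerisation at C3 may not keep pace with reduction, which would erode both diastereo- and enantioselectivity. Base-induced retro-oxa-Michael opening may divert material. The fallback replaces reduction/re-oxidation by palladium-catalysed decarboxylative asymmetric protonation, a method known for isoflavanones. It sets out from 15 and comes back at 17, so steps 8 and 9 are skipped. Enolisation of 15 with LiHMDS at −78 °C and O-acylation with allyl chloroformate (C=CCOC(=O)Cl) gives the allyl enol carbonate F3. Pd2(dba)3 with t-Bu-PHOX and Meldrum's acid as proton donor in dioxane at 40 °C releases the palladium enolate and protonates it at C3. The ligand antipode that leads to (S) is to be settled in a pilot run, because the sense of induction depends on the proton source.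

Step 10. Configuration at C3 may partly leak away through enolisation while three phenoxides are released next to an acidic C–H. The fallback avoids late protecting groups altogether. It sets out from 14 and comes back at 18, bypassing steps 7–10. Racemic 14 is separated by preparative enantioselective chromatography (supercritical CO2/alcohol on a polysaccharide carbamate phase). The unwanted (3R)-enantiomer F4 is re-equilibrated to 14 with catalytic triethylamine and fed back into the separation.

Further compounds
F1 | step 5 | 2-[5-prenyl-2,4-bis(triisopropylsilyloxy)phenyl]prop-2-enal | C=C(C=O)c1cc(CC=C(C)C)c(O[Si](C(C)C)(C(C)C)C(C)C)cc1O[Si](C(C)C)(C(C)C)C(C)C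
F2 | step 5 | rac-1,2-bis[5-prenyl-2,4-bis(triisopropylsilyloxy)phenyl]prop-2-en-1-ol | C=C(C(O)c1cc(CC=C(C)C)c(O[Si](C(C)C)(C(C)C)C(C)C)cc1O[Si](C(C)C)(C(C)C)C(C)C)c1cc(CC=C(C)C)c(O[Si](C(C)C)(C(C)C)C(C)C)cc1O[Si](C(C)C)(C(C)C)C(C)C
F3 | step 8 | allyl 6-prenyl-3-[5-prenyl-2,4-bis(triisopropylsilyloxy)phenyl]-7-(triisopropylsilyloxy)-2H-chromen-4-yl carbonate | C=CCOC(=O)OC1=C(c2cc(CC=C(C)C)c(O[Si](C(C)C)(C(C)C)C(C)C)cc2O[Si](C(C)C)(C(C)C)C(C)C)COc2cc(O[Si](C(C)C)(C(C)C)C(C)C)c(CC=C(C)C)cc12
F4 | step 10 | (3R)-3-(2,4-dihydroxy-5-prenylphenyl)-7-hydroxy-6-prenylchroman-4-one | CC(C)=CCc1cc2c(cc1O)OC[C@@H](c1cc(CC=C(C)C)c(O)cc1O)C2=O
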